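**Retrosynthetic overview**

1. Target ⇐ ester hydrolysis, C-8 ketone methylenation, enone hydrogenation, C-2 acylation, C-9 α′-alkylation (side chain from methyl hydrogen (S)-3-methylglutarate), C-2 reduction and C-5 epimerisation of a bicyclic enedione.
2. Bicyclic enedione ⇐ key step: ring A is closed on a ring-B dienol ester by forming C-1–C-2 (carbanion acyl shift) and C-4–C-5 (vinylogous Michael addition); the 3-methylbut-2-enoyl group supplies C-2, C-3, C-4 and both methyls on C-4.
3. Enabling feature: C-8, the later exocyclic-methylene carbon of ring B, is a latent ketone 1,3 to the quaternary C-10. Its dienol oxygen holds the acyl unit one six-membered transition state (C-1, C-10, C-9, C-8, O, C-2) away from a C-1 carbanion, and the C-6=C-7 double bond relays the released enolate to C-5.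
4. Dienol ester ⇐ 5,5-disubstituted cyclohexenone ⇐ asymmetric conjugate methylation (C-10) of an enone made by Birch dearomatisation of 3-methoxybenzyl alcohol.
5. Ring order: ring B (from the arene) first, ring A in the key step.

Key step: step 7

Remarks on the chemistry:
- Bicyclic compounds are named with labdane numbering (ring A: C-1 to C-5 and C-10; ring B: C-5 to C-10; C-20 is the methyl on C-10).
- The ligand antipode in step 3 is assumed to be the one that gives the (R)-ketone; otherwise its mirror image is taken.
- Methyl hydrogen (S)-3-methylglutarate and 3-methylbut-2-enoic anhydride are taken as commercial (the first is otherwise made in one step by alkaloid-mediated methanolysis of 3-methylglutaric anhydride, the second from the acid).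

**Route**

Step 1
Reactants: 1 3-methoxybenzyl alcohol
Product: 3 3-(hydroxymethyl)cyclohex-2-en-1-one, via (5-methoxycyclohexa-1,4-dien-1-yl)methanol 2 (not isolated)
Conditions: Li, NH3 (l), t-BuOH, THF, −78 °C; then 2 M HCl, THF, 25 °C
Reagents that add atoms: water, O
Why: Birch reduction of the anisole ring (the benzylic oxygen carried as its lithium alkoxide) should give the 2,5-dihydroanisole, whose enol ether is hydrolysed and conjugated by acid; no stereocentre is formed.

Step 2
Reactants: 3 3-(hydroxymethyl)cyclohex-2-en-1-one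
Product: 4 3-[(trimethylsilyloxy)methyl]cyclohex-2-en-1-one
Conditions: Me3SiCl, imidazole, CH2Cl2, 0 °C
Reagents that add atoms: chlorotrimethylsilane, C[Si](C)(C)Cl
Why: O-silylation masks the hydroxyl for the organoaluminium step; no stereocentre is involved.

Step 3
Reactants: 4 3-[(trimethylsilyloxy)methyl]cyclohex-2-en-1-one
Product: 6 (R)-3-(hydroxymethyl)-3-methylcyclohexan-1-one, via (R)-3-methyl-3-[(trimethylsilyloxy)methyl]cyclohexan-1-one 5 (not isolated)
Conditions: AlMe3, copper thiophene-2-carboxylate Cu(O2CC4H3S) (2 mol%), (S)-1,1'-binaphthyl-2,2'-diyl N,N-bis[(R)-1-phenylethyl]phosphoramidite (4 mol%), Et2O, −30 °C; then 1 M HCl, THF, 25 °C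
Reagents that add atoms: trimethylaluminium, C[Al](C)C
Why: copper-catalysed asymmetric conjugate addition of methyl to the β-substituted enone should create the quaternary C-10 with the configuration fixed by the chiral phosphoramidite ligand, and the acidic work-up removes the silyl group.

Step 4
Reactants: 6 (R)-3-(hydroxymethyl)-3-methylcyclohexan-1-one
Product: 8 (R)-5-(hydroxymethyl)-5-methylcyclohex-2-en-1-one, via bis-silyl enol ether 7 (not isolated)
Conditions: LiN(iPr)2 (2.2 equiv), Me3SiCl, THF, −78 °C; then Pd(OAc)2 (1.05 equiv), MeCN, 25 °C; 1 M HCl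
Reagents that add atoms: none
Why: kinetic deprotonation away from the neopentyl C-9 followed by Saegusa–Ito oxidation should place the double bond at C-6/C-7 (desaturation toward the quaternary C-10 is impossible), and C-10 is untouched.

Step 5
Reactants: 8 (R)-5-(hydroxymethyl)-5-methylcyclohex-2-en-1-one
Product: 9 (R)-5-(iodomethyl)-5-methylcyclohex-2-en-1-one
Conditions: I2, PPh3, imidazole, toluene, 80 °C
Reagents that add atoms: iodine, II
Why: Appel-type iodination of the primary neopentyl alcohol through its alkoxyphosphonium salt; C-10 is untouched.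

Step 6
Reactants: 9 (R)-5-(iodomethyl)-5-methylcyclohex-2-en-1-one; 10 3-methylbut-2-enoic anhydride
Product: 11 (S)-5-(iodomethyl)-5-methylcyclohexa-1,3-dien-1-yl 3-methylbut-2-enoate
Conditions: 10 (3 equiv), TsOH·H2O (5 mol%), toluene, 90 °C
Reagents that add atoms: none
Why: acid-catalysed enol acylation under thermodynamic control should give the linearly conjugated dienol ester (as with isophorone), and avoiding base keeps an enolate from displacing the iodide; the descriptor changes by priority only.

Step 7
Reactants: 11 (S)-5-(iodomethyl)-5-methylcyclohexa-1,3-dien-1-yl 3-methylbut-2-enoate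
Product: 14 (5S,10S)-4,4,10-trimethyl-cis-decal-6-ene-2,8-dione, via lithium dienolate 12 (not isolated), via lithium enolate 13 (not isolated)
Conditions: t-BuLi (2.1 equiv), Et2O/pentane, −100 °C; then THF, −78 → 0 °C; AcOH, −78 °C
Reagents that add atoms: none
Why: Proposed new method: iodine–lithium exchange at −100 °C (faster than addition of t-BuLi to the ester) should give the alkyllithium at C-1, which attacks the dienol ester carbonyl through a six-membered transition state (C-1, C-10, C-9, C-8, O, C-2) and expels the ring-B dienolate 12, so that the C-1–C-2 bond, the enone acceptor and the C-5 nucleophile arise in one event; on warming, the γ-carbon C-5 of the dienolate adds to the β,β-dimethyl enone carbon C-4 to give enolate 13 and, after protonation, 14. The closest known reaction types are the halogen–lithium-exchange-initiated intramolecular acylation of iodo esters (Parham-type cyclisation), the base-induced O-to-C acyl shift of enol esters (Baker–Venkataraman rearrangement) and the vinylogous Michael addition of dienolates to β,β-disubstituted enones. Ring A is closed by a 6-endo-trig Michael addition in which the enolate double bond is exocyclic to the new ring. The only new stereocentre, C-5, is set by the tether: C-4 can reach C-5 only on the face that carries C-1, which gives the cis-fused product (corrected in step 8). The step needs 1,2- and not 1,4-attack of the alkyllithium, secured because only the carbonyl carbon lies within a six-membered transition state, and γ- and not α-attack of the dienolate, secured because α-attack at C-4 would need an eight-membered ring and the aldol addition of C-7 to C-2 is reversible. The quaternary C-10 excludes β-elimination and aromatisation.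

Step 8
Reactants: 14 (5S,10S)-4,4,10-trimethyl-cis-decal-6-ene-2,8-dione
Product: 15 (5R,10S)-4,4,10-trimethyl-trans-decal-6-ene-2,8-dione
Conditions: KOtBu (0.3 equiv), t-BuOH/THF, 25 °C; NH4Cl (aq)
Reagents that add atoms: none
Why: vinylogous epimerisation: reversible γ-deprotonation gives the extended dienolate with C-5 sp2, and reprotonation at C-5 from the face opposite the syn-axial C-20 and 4-methyl groups should give the trans-fused enone, which is also expected to be the more stable epimer.

Step 9
Reactants: 15 (5R,10S)-4,4,10-trimethyl-trans-decal-6-ene-2,8-dione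
Product: 17 (2S,5R,10S)-2-hydroxy-4,4,10-trimethyl-trans-decal-6-en-8-one, via 2,8-diol 16 (not isolated)
Conditions: NaBH4, CeCl3·7H2O, MeOH, 0 → 25 °C; then MnO2, CH2Cl2, 25 °C
Reagents that add atoms: none
Why: Luche-type borohydride reduction takes both carbonyls, hydride reaching the doubly neopentyl C-2 ketone from the equatorial side because the axial side is closed by the syn-axial C-20 and 4-methyl groups, which gives the axial 2-alcohol cis to C-20; MnO2 then reoxidises only the allylic 8-alcohol.

Step 10
Reactants: 18 methyl hydrogen (S)-3-methylglutarate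
Product: 19 methyl (S)-5-hydroxy-3-methylpentanoate
Conditions: BH3·SMe2, THF, 0 → 25 °C; MeOH
Reagents that add atoms: none
Why: chemoselective borane reduction of the carboxylic acid beside the ester; the stereocentre is not touched.

Step 11
Reactants: 19 methyl (S)-5-hydroxy-3-methylpentanoate
Product: 20 methyl (R)-5-iodo-3-methylpentanoate
Conditions: I2, PPh3, imidazole, CH2Cl2, 0 °C
Reagents that add atoms: iodine, II
Why: Appel-type iodination of the primary alcohol; the stereocentre is untouched and its descriptor changes by priority only.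

Step 12
Reactants: 17 (2S,5R,10S)-2-hydroxy-4,4,10-trimethyl-trans-decal-6-en-8-one; 20 methyl (R)-5-iodo-3-methylpentanoate
Product: 22 methyl (2S,5R,9R,10R,13S)-2-hydroxy-8-oxo-17-norlabd-6-en-15-oate, via dilithium alkoxide dienolate 21 (not isolated)
Conditions: LiN(iPr)2 (2.1 equiv), THF, −78 °C; then 20, DMPU, −78 → −20 °C; NH4Cl (aq)
Reagents that add atoms: none
Why: kinetic α′-deprotonation of the enone (C-7 is sp2, so only C-9 can be enolised) and alkylation of the cross-conjugated dienolate by the primary iodide, the electrophile entering C-9 on the face opposite the axial C-20 methyl of the neighbouring C-10, which places the side chain trans to C-20; C-13 is brought in by 20.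

Step 13
Reactants: 22 methyl (2S,5R,9R,10R,13S)-2-hydroxy-8-oxo-17-norlabd-6-en-15-oate
Product: 23 methyl (2S,5R,9R,10R,13S)-2-(3-methylbutanoyloxy)-8-oxo-17-norlabd-6-en-15-oate
Conditions: 3-methylbutanoyl chloride, pyridine, DMAP (cat.), CH2Cl2, 0 → 40 °C
Reagents that add atoms: 3-methylbutanoyl chloride, CC(C)CC(=O)Cl
Why: DMAP-catalysed acylation of the hindered axial 2-hydroxyl, with retention because the C–O bond is not broken.

Step 14
Reactants: 23 methyl (2S,5R,9R,10R,13S)-2-(3-methylbutanoyloxy)-8-oxo-17-norlabd-6-en-15-oate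
Product: 24 methyl (2S,5R,9R,10R,13S)-2-(3-methylbutanoyloxy)-8-oxo-17-norlabdan-15-oate
Conditions: H2 (1 atm), Pd/C, EtOAc, 25 °C
Reagents that add atoms: none
Why: heterogeneous hydrogenation of the enone double bond turns C-6 and C-7 into methylene groups; no stereocentre is formed and the neutral medium should leave the epimerisable C-9 alone.

Step 15
Reactants: 24 methyl (2S,5R,9R,10R,13S)-2-(3-methylbutanoyloxy)-8-oxo-17-norlabdan-15-oate
Product: 25 methyl (2S,5R,9S,10R,13S)-2-(3-methylbutanoyloxy)labd-8(17)-en-15-oate
Conditions: Zn, CH2Br2, TiCl4, THF/CH2Cl2, 0 → 25 °C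
Reagents that add atoms: dibromomethane, BrCBr
Why: Takai–Lombardo methylenation should convert the hindered, enolisable C-8 ketone into the exocyclic methylene without base, so the axial C-9 side chain is not epimerised and both esters survive (the C-9 descriptor changes by priority only).

Step 16
Reactants: 25 methyl (2S,5R,9S,10R,13S)-2-(3-methylbutanoyloxy)labd-8(17)-en-15-oate
Product: 26 (2S,5R,9S,10R,13S)-2-(3-methylbutanoyloxy)labd-8(17)-en-15-oic acid
Conditions: LiOH, THF/MeOH/H2O, 0 °C; then 1 M HCl to pH 4, 0 °C
Reagents that add atoms: lithium hydroxide, [Li+].[OH-]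
Why: saponification of the unhindered primary methyl ester, the axial 2-ester flanked by two syn-axial methyl groups being expected to hydrolyse far more slowly; no stereocentre is affected.

**Compound list**

1 | 3-methoxybenzyl alcohol | COc1cccc(CO)c1 | starting material
2 | (5-methoxycyclohexa-1,4-dien-1-yl)methanol | COC1=CCC=C(CO)C1 | intermediate
3 | 3-(hydroxymethyl)cyclohex-2-en-1-one | O=C1C=C(CO)CCC1 | intermediate
4 | 3-[(trimethylsilyloxy)methyl]cyclohex-2-en-1-one | O=C1C=C(CO[Si](C)(C)C)CCC1 | intermediate
5 | (R)-3-methyl-3-[(trimethylsilyloxy)methyl]cyclohexan-1-one | O=C1C[C@](C)(CO[Si](C)(C)C)CCC1 | intermediate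
6 | (R)-3-(hydroxymethyl)-3-methylcyclohexan-1-one | O=C1C[C@](C)(CO)CCC1 | intermediate
7 | (R)-trimethyl{[5-methyl-5-(trimethylsilyloxymethyl)cyclohex-1-en-1-yl]oxy}silane | C[Si](C)(C)OC1=CCC[C@@](C)(CO[Si](C)(C)C)C1 | intermediate
8 | (R)-5-(hydroxymethyl)-5-methylcyclohex-2-en-1-one | O=C1C[C@](C)(CO)CC=C1 | intermediate
9 | (R)-5-(iodomethyl)-5-methylcyclohex-2-en-1-one | O=C1C[C@](C)(CI)CC=C1 | intermediate
10 | 3-methylbut-2-enoic anhydride | CC(C)=CC(=O)OC(=O)C=C(C)C | starting material
11 | (S)-5-(iodomethyl)-5-methylcyclohexa-1,3-dien-1-yl 3-methylbut-2-enoate | CC(C)=CC(=O)OC1=CC=C[C@@](C)(CI)C1 | intermediate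
12 | lithium 5-methyl-5-(4-methyl-2-oxopent-3-en-1-yl)cyclohexa-1,3-dien-1-olate (dienolate after the acyl shift) | [Li+].[O-]C1=CC=C[C@@](C)(CC(=O)C=C(C)C)C1 | intermediate
13 | lithium C-2 enolate of the cis-fused Michael adduct | [Li+].[O-]C1=CC(C)(C)[C@@H]2C=CC(=O)C[C@]2(C)C1 | intermediate
14 | (5S,10S)-4,4,10-trimethyl-cis-decal-6-ene-2,8-dione (H-5 and C-20 syn) | O=C1CC(C)(C)[C@@H]2C=CC(=O)C[C@]2(C)C1 | intermediate
15 | (5R,10S)-4,4,10-trimethyl-trans-decal-6-ene-2,8-dione (H-5 and C-20 anti) | O=C1CC(C)(C)[C@H]2C=CC(=O)C[C@]2(C)C1 | intermediate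
16 | 4,4,10-trimethyl-trans-decal-6-ene-2,8-diol (2-OH axial and cis to C-20; C-8 epimers) | O[C@H]1CC(C)(C)[C@H]2C=CC(O)C[C@]2(C)C1 | intermediate
17 | (2S,5R,10S)-2-hydroxy-4,4,10-trimethyl-trans-decal-6-en-8-one (2-OH axial, cis to C-20) | O[C@H]1CC(C)(C)[C@H]2C=CC(=O)C[C@]2(C)C1 | intermediate
18 | methyl hydrogen (S)-3-methylglutarate | OC(=O)C[C@H](C)CC(=O)OC | starting material
19 | methyl (S)-5-hydroxy-3-methylpentanoate | OCC[C@H](C)CC(=O)OC | intermediate
20 | methyl (R)-5-iodo-3-methylpentanoate | ICC[C@H](C)CC(=O)OC | intermediate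
21 | dilithium 2-alkoxide 8,9-dienolate of 17 | [Li+].[Li+].[O-][C@H]1CC(C)(C)[C@H]2C=CC([O-])=C[C@]2(C)C1 | intermediate
22 | methyl (2S,5R,9R,10R,13S)-2-hydroxy-8-oxo-17-norlabd-6-en-15-oate | O[C@H]1CC(C)(C)[C@H]2C=CC(=O)[C@H](CC[C@H](C)CC(=O)OC)[C@]2(C)C1 | intermediate
23 | methyl (2S,5R,9R,10R,13S)-2-(3-methylbutanoyloxy)-8-oxo-17-norlabd-6-en-15-oate | CC(C)CC(=O)O[C@H]1CC(C)(C)[C@H]2C=CC(=O)[C@H](CC[C@H](C)CC(=O)OC)[C@]2(C)C1 | intermediate
24 | methyl (2S,5R,9R,10R,13S)-2-(3-methylbutanoyloxy)-8-oxo-17-norlabdan-15-oate | CC(C)CC(=O)O[C@H]1CC(C)(C)[C@H]2CCC(=O)[C@H](CC[C@H](C)CC(=O)OC)[C@]2(C)C1 | intermediate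
25 | methyl (2S,5R,9S,10R,13S)-2-(3-methylbutanoyloxy)labd-8(17)-en-15-oate | CC(C)CC(=O)O[C@H]1CC(C)(C)[C@H]2CCC(=C)[C@H](CC[C@H](C)CC(=O)OC)[C@]2(C)C1 | intermediate
26 | (2S,5R,9S,10R,13S)-2-(3-methylbutanoyloxy)labd-8(17)-en-15-oic acid (CNP0168901.1) | CC(C)CC(=O)O[C@H]1CC(C)(C)[C@H]2CCC(=C)[C@H](CC[C@H](C)CC(=O)O)[C@]2(C)C1 | target

**Step count**

Total step count: 16. Longest linear sequence: 14 steps (steps 1–9 and 12–16); steps 10–11 make the side-chain iodide.

**Steps most likely to fail**

1. Step 7 (proposed new method). Addition of t-BuLi to the ester carbonyl may compete with the exchange. After the acyl shift, the dienolate may be lost by proton transfer from the new enone or stay parked as the reversible C-7 aldolate, so that ring A does not close. Fallback with known chemistry: it sets out from 11, which is taken through the same exchange and acyl shift at −100 °C, but the dienolate is trapped with Me3SiCl to give the silyl dienol ether of the acyl-shift ketone F1. Isolated F1 is then cyclised with TiCl4 in CH2Cl2 at −78 °C (intramolecular vinylogous Mukaiyama–Michael addition, again tether-controlled) and the route is rejoined at 14.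

2. Step 12. C-alkylation at the neopentyl α′-carbon may be slow, so that proton exchange, O-alkylation and loss of configuration at C-9 compete. Fallback: it sets out from 17, which is converted with LiN(iPr)2 and Me3SiCl into the bis-silyl compound F2 (silyl ether plus cross-conjugated silyl dienol ether). Mukaiyama–Michael addition of F2 to methyl vinyl ketone (BF3·OEt2, CH2Cl2, −78 °C, acidic work-up), again from the face opposite C-20, gives the hydroxy enedione F3, which is acylated with 3-methylbutanoyl chloride (pyridine, DMAP) to the ester F4. Horner–Wadsworth–Emmons reaction of the methyl ketone with trimethyl phosphonoacetate and NaH gives the (E)-enoate F5. Copper hydride conjugate reduction (Cu(OAc)2 cat., p-tol-BINAP antipode chosen for 13S, polymethylhydrosiloxane, t-BuOH, toluene) then sets C-13 and saturates the ring enone, and the route is rejoined at 24.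

3. Step 8. The equilibration at the ring fusion may stop at a mixture of C-5 epimers or drain into the deconjugated isomer. Fallback: it sets out from 14, which is deprotonated with KOtBu (1.5 equiv, t-BuOH/THF) and quenched into cold aqueous AcOH to give the deconjugated Δ5 dione F6, in which C-5 is sp2. Hydrogenation (H2, PtO2, EtOAc) from the face opposite the C-20 and axial 4-methyl groups gives the trans-decalindione F7. 2-Iodoxybenzoic acid in DMSO at 70 °C, which can desaturate only toward C-6/C-7, then returns the route to 15.

Further compounds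
F1 | step 7 | (R)-4-methyl-1-[1-methyl-5-(trimethylsilyloxy)cyclohexa-2,4-dien-1-yl]pent-3-en-2-one | C[Si](C)(C)OC1=CC=C[C@@](C)(CC(=O)C=C(C)C)C1
F2 | step 12 | bis(trimethylsilyl) derivative of 17 (2-silyl ether, 8-silyloxy-6,8-diene) | C[Si](C)(C)O[C@H]1CC(C)(C)[C@H]2C=CC(O[Si](C)(C)C)=C[C@]2(C)C1
F3 | step 12 | 2-hydroxy-4,4,10-trimethyl-9-(3-oxobutyl)-trans-decal-6-en-8-one (side chain trans to C-20) | O[C@H]1CC(C)(C)[C@H]2C=CC(=O)[C@H](CCC(C)=O)[C@]2(C)C1
F4 | step 12 | 3-methylbutanoate of F3 | CC(C)CC(=O)O[C@H]1CC(C)(C)[C@H]2C=CC(=O)[C@H](CCC(C)=O)[C@]2(C)C1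
F5 | step 12 | methyl (E)-2-(3-methylbutanoyloxy)-8-oxo-17-norlabda-6,13-dien-15-oate | CC(C)CC(=O)O[C@H]1CC(C)(C)[C@H]2C=CC(=O)[C@H](CC/C(C)=C/C(=O)OC)[C@]2(C)C1
F6 | step 8 | (10R)-4,4,10-trimethyldecal-5-ene-2,8-dione | O=C1CC(C)(C)C2=CCC(=O)C[C@]2(C)C1
F7 | step 8 | 4,4,10-trimethyl-trans-decalin-2,8-dione (H-5 and C-20 anti) | O=C1CC(C)(C)[C@H]2CCC(=O)C[C@]2(C)C1
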